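The blue run was charged with more solid substrate than the grey flask, 0.075 M against 0.050 M, yet I read nearly the same loss of solid from both, 0.00255 M h⁻¹ and 0.00244 M h⁻¹.

| flask | solid substrate | solid reagent | remark | time |
|---|---|---|---|---|
| grey | 0.050 M | 1.5 equiv | the very flask that is asked about, followed so far |  |
| blue | 0.075 M | 1.5 equiv | run made earlier |  |
| flask | 0.050 M | 1.50 equiv |  | 20 h |

| run | time / h | target / % | solid substrate / % |
|---|---|---|---|
| grey | 0.667 | 2 | 94 |
| grey | 2.00 | 2 | 89 |
| grey | 4.00 | 9 | 77 |
| grey | 6.00 | 14 | 67 |
| grey | 8.00 | 25 | 61 |
| blue | 1.00 | 2 | 96 |
| blue | 2.00 | 3 | 90 |
| blue | 4.00 | 6 | 84 |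
| blue | 8.00 | 17 | 72 |
| blue | 15.0 | 38 | 49 |

(readings scatter by 1.5 percentage points)

- solid, in amounts per volume of the solution: solid substrate, solid reagent
- at the start none of the solid substrate is in solution
- at the start none of the solid reagent is in solution

- south: doubling the solubility of the solid substrate, all else as stated
- west: doubling the solubility of the solid reagent, all else as stated
- north: doubling the dissolution coefficient of the solid reagent, all else as stated
- east: doubling the dissolution coefficient of the solid substrate, all else as stated

1. the target standing at 20 h, as a percentage of the solid substrate charged
2. the change that raises the amount of target at 20 h, in percent of the solid substrate charged most ("none" if none brings more than 2 percentage points) (south / west / north / east / none)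
3. amount of target at 20 h, in percent of the solid substrate charged, after north

A constant rate integrates to a straight line, so I expected the grey flask to have lost 97.5 % of its solid at 20 h. At 8.00 h, 14.0 % of the charge had left the solid without being target; I called this the waiting share. Holding that share steady, I reckoned 83.5 % of target. The forecast was a separate judgement and gave 80 %, with south as the best change and 81 % after north, on the ground: “So the process is zero-order, set by a saturated solution rather than by the solid charged”.

The flask gave 53.2 %. South was the best change, with a gain of 23 percentage points, and north gave 49.4 %.

    solid substrate ⇌ dissolved substrate, rate k1*(cs1 - [dissolved substrate]) while solid is left; crystals form when [dissolved substrate] > cs1 (solubility = 33.0 mM, k = 0.0930 h⁻¹)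
    dissolved substrate + partner → target (k = 9.50 M⁻¹ h⁻¹)
    partner → side product (k = 0.130 h⁻¹)
    2 solid substrate → homo dimer (k = 0.00990 M⁻¹ h⁻¹)
    solid reagent ⇌ partner, rate k5*(cs5 - [partner]) while solid is left; crystals form when [partner] > cs5 (solubility = 49.0 mM, k = 0.360 h⁻¹)

In the grey flask at 20.0 h, the waiting share had grown from 14.0 % to 35.6 %, nearly all of it dissolved substrate, with [partner] down to 0.00210 M. Its solid reagent, the limiting reagent here, stood at 0 % by 10.0 h. The low solubility of dissolved substrate and the step from partner to side product acted together, each a part of the cause: the run without the first gave 88.2 % of target and the run without the second 86.2 %, against 53.2 %. The neighbour flask with 0.013 M of solid substrate had 0 % of its solid left, and its waiting share stood at 52.1 % beside 47.9 % of target.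

Readings and results were generated by integration for substances that don't exist; the scatter is artificial.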